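**Retrosynthetic overview**
1. Target 8 comes from one global hydrogenolysis (14 O‑benzyl groups and 2 C8–Br bonds) of the protected dibromo dimer 7.
2. The only skeletal disconnection is the C4(upper)–C6(lower) interflavan bond. 7 arises by anodic dehydrogenative homodimerisation of one monomer, 5, which supplies C4–H as the latent cation and C6–H as the nucleophile.
3. The C8 bromine in 5 blocks the normally preferred 4→8 mode, so only 4→6 coupling remains. 5 comes from hepta‑O‑benzyl epicatechin gallate 4 by bromination.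
4. 4 comes from esterification of tetra‑O‑benzyl‑epicatechin 2 (made from (−)‑epicatechin 1 and BnBr) with 3,4,5‑tris(benzyloxy)benzoic acid 3.
5. No ring is formed. The A, B and C rings and C2/C3 of both units are bought in 1, and the galloyl ring in 3. C4 of the upper unit is the only new stereocentre and is set by the substrate.

Assumption: (−)‑epicatechin (≥98 %) and 3,4,5‑tris(benzyloxy)benzoic acid are treated as commercially available; the former is the only source of chirality.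

**Step 1**
Reactants: 1 (−)‑epicatechin
Product: 2 5,7,3',4'‑tetra‑O‑benzyl‑(−)‑epicatechin, i.e. (2R,3R)‑5,7‑bis(benzyloxy)‑2‑[3,4‑bis(benzyloxy)phenyl]chroman‑3‑ol
Conditions: BnBr (4.4 equiv), K2CO3 (5 equiv), degassed DMF, Ar, 0 °C → rt, 24 h
Reagents that add atoms: benzyl bromide, BrCc1ccccc1
Why: Williamson O‑alkylation with a carbonate base ionises only the four phenols and leaves the secondary 3‑OH free, and because no bond to C2 or C3 is broken the 2R,3R configuration bought in 1 is kept.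

**Step 2**
Reactants: 2 5,7,3',4'‑tetra‑O‑benzyl‑(−)‑epicatechin; 3 3,4,5‑tris(benzyloxy)benzoic acid
Product: 4 hepta‑O‑benzyl‑(−)‑epicatechin 3‑O‑gallate, i.e. (2R,3R)‑5,7‑bis(benzyloxy)‑2‑[3,4‑bis(benzyloxy)phenyl]chroman‑3‑yl 3,4,5‑tris(benzyloxy)benzoate
Conditions: 3 (1.3 equiv), DCC (1.5 equiv), DMAP (0.3 equiv), CH2Cl2, 0 °C → rt, 16 h
Reagents that add atoms: none
Why: Steglich esterification acylates the only free hydroxyl at oxygen, so the C3–O bond is never broken, the 3R centre is retained, and the neutral conditions do not epimerise C2.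

**Step 3**
Reactants: 4 hepta‑O‑benzyl‑(−)‑epicatechin 3‑O‑gallate
Product: 5 8‑bromo‑hepta‑O‑benzyl‑(−)‑epicatechin 3‑O‑gallate (Br on A‑ring C8, between the 7‑OBn group and C8a; 2R,3R)
Conditions: NBS (1.02 equiv), CH2Cl2, dark, −40 → 0 °C
Reagents that add atoms: N‑bromosuccinimide, O=C1CCC(=O)N1Br
Why: Electrophilic aromatic bromination (SEAr) goes to the phloroglucinol‑type A ring, the most electron‑rich arene present, and there to C8 (flanked by one OBn and the ring oxygen) rather than C6 (between two OBn groups), as is standard for O‑benzylated flavan‑3‑ols, and no stereocentre is touched.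

**Step 4**
Reactants: 5 8‑bromo‑hepta‑O‑benzyl‑(−)‑epicatechin 3‑O‑gallate (two molecules: one is oxidised at C4, the other reacts at C6)
Product: 7 8‑bromo‑hepta‑O‑benzyl‑epicatechin 3‑O‑gallate‑(4β→6)‑8‑bromo‑hepta‑O‑benzyl‑epicatechin 3‑O‑gallate, via flavan‑4‑ylium cation 6 (not isolated)
Conditions: RVC(+) | Pt wire(−), undivided (quasi‑divided) cell, DDQ (15 mol %), n‑Bu4NPF6 (0.1 M), CH2Cl2/HFIP 4:1, 3 Å MS, [5] = 0.15 M, 0 °C, E(anode) ≈ +1.1 V vs Ag/AgCl, ≈0.45 F/mol, stopped at ≈35 % conversion; unreacted 5 recovered and recycled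
Reagents that add atoms: none
Why: Proposed new method: anodically driven, DDQ‑mediated dehydrogenative C(sp3)–H/C(sp2)–H homocoupling of a flavan, in which DDQ removes the pseudo‑axial 4β‑H of 5 as hydride (the same C4‑selective event as in the known DDQ C4‑oxygenation of O‑benzylated flavan‑3‑ols, with benzyl ethers, C2–H and the gallate left alone by ground‑state DDQ), HFIP sustains cation 6 without capturing it irreversibly, a second molecule of 5 can attack only through C6 because C8 carries Br, and it attacks from the β face because the 2‑aryl group and the axial 3‑O‑galloyl group (whose C=O leans over the empty orbital) both lie on the α face, which sets C4 as 4β (3,4‑trans) by substrate control alone; DDQH2 is reoxidised at the anode about 0.3 V below the onset of 5, the two protons leave as H2 at the cathode, and the charge limit keeps monomer 5 in large excess over 7 so that 6 is intercepted mainly by 5 and chain growth stays minor; the closest known reaction types are DDQ‑mediated cross‑dehydrogenative benzylic C–H/arene coupling, anodic regeneration of DDQ, and Lewis‑acid 4→6 coupling of 8‑halo‑capped flavans.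

**Step 5**
Reactants: 7 protected 8,8'‑dibromo (4β→6) dimer
Product: 8 procyanidin B‑5 3,3'‑di‑O‑gallate
Conditions: H2 (1 atm), 20 % Pd(OH)2/C, NaOAc (2.5 equiv), THF/MeOH/H2O 10:10:1, rt, 12 h; filter under Ar, Sephadex LH‑20, lyophilise
Reagents that add atoms: none
Why: Catalytic hydrogenolysis cleaves all fourteen aryl benzyl ethers and hydrodebrominates both C8–Br bonds in one operation, the acetate buffer takes up HBr so the acid‑labile interflavan bond survives, and the esters, the C2–O1 bonds and all five stereocentres are untouched, as is usual for benzylated procyanidin gallates.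

**Compound list**
1 | (−)‑epicatechin (2R,3R) | O[C@@H]1Cc2c(O)cc(O)cc2O[C@@H]1c1ccc(O)c(O)c1 | starting material
2 | 5,7,3',4'‑tetra‑O‑benzyl‑(−)‑epicatechin (2R,3R; 3‑OH free) | O[C@@H]1Cc2c(OCc3ccccc3)cc(OCc3ccccc3)cc2O[C@@H]1c1ccc(OCc2ccccc2)c(OCc2ccccc2)c1 | intermediate
3 | 3,4,5‑tris(benzyloxy)benzoic acid | OC(=O)c1cc(OCc2ccccc2)c(OCc2ccccc2)c(OCc2ccccc2)c1 | starting material
4 | hepta‑O‑benzyl‑(−)‑epicatechin 3‑O‑gallate (2R,3R) | O=C(O[C@@H]1Cc2c(OCc3ccccc3)cc(OCc3ccccc3)cc2O[C@@H]1c1ccc(OCc2ccccc2)c(OCc2ccccc2)c1)c1cc(OCc2ccccc2)c(OCc2ccccc2)c(OCc2ccccc2)c1 | intermediate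
5 | 8‑bromo‑hepta‑O‑benzyl‑(−)‑epicatechin 3‑O‑gallate (2R,3R) | O=C(O[C@@H]1Cc2c(OCc3ccccc3)cc(OCc3ccccc3)c(Br)c2O[C@@H]1c1ccc(OCc2ccccc2)c(OCc2ccccc2)c1)c1cc(OCc2ccccc2)c(OCc2ccccc2)c(OCc2ccccc2)c1 | intermediate
6 | (2R,3R)‑8‑bromo‑5,7‑bis(benzyloxy)‑2‑[3,4‑bis(benzyloxy)phenyl]‑3‑[3,4,5‑tris(benzyloxy)benzoyloxy]chroman‑4‑ylium (C4 benzylic cation, not isolated) | O=C(O[C@@H]1[CH+]c2c(OCc3ccccc3)cc(OCc3ccccc3)c(Br)c2O[C@@H]1c1ccc(OCc2ccccc2)c(OCc2ccccc2)c1)c1cc(OCc2ccccc2)c(OCc2ccccc2)c(OCc2ccccc2)c1 | intermediate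
7 | 8,8'‑dibromo‑tetradeca‑O‑benzyl‑procyanidin B‑5 3,3'‑di‑O‑gallate (both units 2R,3R; upper C4 is 4β, trans to the 3‑O‑galloyl group; bond C4 upper to C6 lower) | O=C(O[C@@H]1[C@@H](c2c(OCc4ccccc4)c(Br)c3c(c2OCc4ccccc4)C[C@@H](OC(=O)c2cc(OCc4ccccc4)c(OCc4ccccc4)c(OCc4ccccc4)c2)[C@@H](c2ccc(OCc4ccccc4)c(OCc4ccccc4)c2)O3)c2c(OCc4ccccc4)cc(OCc4ccccc4)c(Br)c2O[C@@H]1c1ccc(OCc4ccccc4)c(OCc4ccccc4)c1)c1cc(OCc4ccccc4)c(OCc4ccccc4)c(OCc4ccccc4)c1 | intermediate
8 | procyanidin B‑5 3,3'‑di‑O‑gallate, i.e. epicatechin 3‑O‑gallate‑(4β→6)‑epicatechin 3‑O‑gallate | O=C(O[C@@H]1[C@@H](c2c(O)cc3c(c2O)C[C@@H](OC(=O)c2cc(O)c(O)c(O)c2)[C@@H](c2ccc(O)c(O)c2)O3)c2c(O)cc(O)cc2O[C@@H]1c1ccc(O)c(O)c1)c1cc(O)c(O)c(O)c1 | target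

**Total step count:** 5. **Longest linear sequence:** 5 (1 → 2 → 4 → 5 → 7 → 8).

**Three steps most likely to fail**

*Step 4 (the proposed new step).*
- Hydride abstraction from the 8‑bromo, 3‑O‑acyl‑deactivated flavan may be slow.
- DDQ may shuttle between the electrodes and waste charge.
- Cation 6 may lose H‑3 to give a flav‑3‑ene, which is then over‑oxidised to a flavylium salt.
- Chain growth may continue to 4→6 trimers.

The fallback uses known chemistry only and oxidises C4 before the deactivating ester is put on. It sets out from 2. DDQ (2 equiv) and 2‑ethoxyethanol in CH2Cl2 at rt give 4β‑(2‑ethoxyethoxy)‑5,7,3',4'‑tetra‑O‑benzyl‑epicatechin F1. NBS in CH2Cl2 at −40 °C caps it to give 8‑bromo‑4β‑(2‑ethoxyethoxy)‑5,7,3',4'‑tetra‑O‑benzyl‑epicatechin F2. DCC/DMAP esterification with 3 gives 8‑bromo‑4β‑(2‑ethoxyethoxy)‑hepta‑O‑benzyl‑epicatechin 3‑O‑gallate F3. TMSOTf in CH2Cl2 (−78 → −30 °C) then couples F3 with 5 (3 equiv, the excess recovered) in the established Lewis‑acid, halo‑capped 4→6 mode. Attack is again from the β face, and the fallback comes back to the route at 7.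

*Step 5.*
- Hydrodebromination of the two hindered C8–Br bonds may be incomplete.
- Bromide may poison the catalyst.
- HBr may cleave the interflavan bond while fourteen benzyl groups are still being removed.

The fallback separates the two reductions. It sets out from 7. Pd(OAc)2/SPhos with sodium formate in DMF at 80 °C (Pd‑catalysed formate hydrodehalogenation) gives tetradeca‑O‑benzyl‑procyanidin B‑5 3,3'‑di‑O‑gallate F4. F4 can be purified on silica as a non‑polar, halide‑free compound. Neutral hydrogenolysis (H2, Pd(OH)2/C, THF/MeOH/H2O) then comes back to the route at 8.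

*Step 3.*
- Some 6‑bromo or 6,8‑dibromo product may form. The 6‑bromo isomer would reopen the 4→8 mode in Step 4.
- These isomers are hard to separate from 5 at the stage of the large, non‑crystalline heptabenzyl ester.

The fallback changes the order of events so that bromination takes place on the small alcohol, where C8 selectivity is established and the product crystallises. It sets out from 2. NBS (1.0 equiv) in CH2Cl2 (−78 °C → rt) gives 8‑bromo‑5,7,3',4'‑tetra‑O‑benzyl‑(−)‑epicatechin F5, which is recrystallised free of regioisomers. DCC/DMAP esterification of F5 with 3 in CH2Cl2 then comes back to the route at 5.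

**Further compounds**
F1 | step 4 | 4β‑(2‑ethoxyethoxy)‑5,7,3',4'‑tetra‑O‑benzyl‑epicatechin | O[C@@H]1[C@@H](OCCOCC)c2c(OCc3ccccc3)cc(OCc3ccccc3)cc2O[C@@H]1c1ccc(OCc2ccccc2)c(OCc2ccccc2)c1
F2 | step 4 | 8‑bromo‑4β‑(2‑ethoxyethoxy)‑5,7,3',4'‑tetra‑O‑benzyl‑epicatechin | O[C@@H]1[C@@H](OCCOCC)c2c(OCc3ccccc3)cc(OCc3ccccc3)c(Br)c2O[C@@H]1c1ccc(OCc2ccccc2)c(OCc2ccccc2)c1
F3 | step 4 | 8‑bromo‑4β‑(2‑ethoxyethoxy)‑hepta‑O‑benzyl‑epicatechin 3‑O‑gallate | O=C(O[C@@H]1[C@@H](OCCOCC)c2c(OCc3ccccc3)cc(OCc3ccccc3)c(Br)c2O[C@@H]1c1ccc(OCc2ccccc2)c(OCc2ccccc2)c1)c1cc(OCc2ccccc2)c(OCc2ccccc2)c(OCc2ccccc2)c1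
F4 | step 5 | tetradeca‑O‑benzyl‑procyanidin B‑5 3,3'‑di‑O‑gallate | O=C(O[C@@H]1[C@@H](c2c(OCc4ccccc4)cc3c(c2OCc4ccccc4)C[C@@H](OC(=O)c2cc(OCc4ccccc4)c(OCc4ccccc4)c(OCc4ccccc4)c2)[C@@H](c2ccc(OCc4ccccc4)c(OCc4ccccc4)c2)O3)c2c(OCc4ccccc4)cc(OCc4ccccc4)cc2O[C@@H]1c1ccc(OCc4ccccc4)c(OCc4ccccc4)c1)c1cc(OCc4ccccc4)c(OCc4ccccc4)c(OCc4ccccc4)c1
F5 | step 3 | 8‑bromo‑5,7,3',4'‑tetra‑O‑benzyl‑(−)‑epicatechin | O[C@@H]1Cc2c(OCc3ccccc3)cc(OCc3ccccc3)c(Br)c2O[C@@H]1c1ccc(OCc2ccccc2)c(OCc2ccccc2)c1
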